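**Retrosynthetic overview**
1. Target 19 ⇐ ene-dione 16: an Evans–Tishchenko reaction with a 4-silyloxybenzaldehyde reduces the C4 ketone (azulene numbering) from the tertiary oxygen and acylates that oxygen in the same event; desilylation finishes.
2. 16 ⇐ oxa-bridged tricycle 14 by SmI2 cleavage of the α-keto C–O bond and oxidation of the liberated allylic alcohol.
3. 14 ⇐ 3-oxidopyrylium ylide 13 by intramolecular [5+2] cycloaddition onto a tethered 1,1-disubstituted alkene. The cyclopentane and the cycloheptenone form together in this step, and the quaternary methyl centre is set by the tertiary carbinol.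
4. 13 ⇐ Achmatowicz pyranone 11 ⇐ furyl diol 10 ⇐ 3-methylfuran + dioxolanone 6.
5. 6 ⇐ (R)-2-hydroxy-3-methylbutanoic acid by Seebach acetalisation and alkylation with self-regeneration of the stereocentre.

Assumption: (R)-2-hydroxy-3-methylbutanoic acid (from D-valine) is taken as the purchased chiral material; carbons that become sp2 in ylide 13 (the carbinol carbon of 10, C2/C6 of 11 and 12) are carried as mixtures.

**Step 1**
Reactants: 1 (R)-2-hydroxy-3-methylbutanoic acid; 2 pivalaldehyde (2,2-dimethylpropanal)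
Product: 3 (2R,5R)-2-tert-butyl-5-(propan-2-yl)-1,3-dioxolan-4-one
Conditions: TsOH·H2O (cat.), H2SO4 (cat.), pentane, reflux, Dean–Stark; recrystallise the cis isomer
Reagents that add atoms: none
Why: Acid-catalysed acetalisation (Seebach dioxolanone) under equilibrating conditions gives the cis acetal, so the new acetal centre is fixed by the purchased carbinol centre.

**Step 2**
Reactants: 3 (2R,5R)-2-tert-butyl-5-(propan-2-yl)-1,3-dioxolan-4-one; 4 4-bromo-2-methylbut-1-ene
Product: 6 (2R,5R)-2-tert-butyl-5-(3-methylbut-3-en-1-yl)-5-(propan-2-yl)-1,3-dioxolan-4-one, via lithium enolate 5 (not isolated)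
Conditions: LDA, THF–DMPU (4:1), −78 °C; then 4, −78 → −30 °C
Reagents that add atoms: none
Why: Self-regeneration of stereocentres: the planar lithium enolate is alkylated (SN2) anti to the tert-butyl group, so the homoallyl chain replaces the former hydrogen with retention and rebuilds the tertiary alkoxy centre.

**Step 3**
Reactants: 6 (2R,5R)-2-tert-butyl-5-(3-methylbut-3-en-1-yl)-5-(propan-2-yl)-1,3-dioxolan-4-one; 7 3-methylfuran
Product: 10 (1RS,2R)-5-methyl-1-(4-methylfuran-2-yl)-2-(propan-2-yl)hex-5-ene-1,2-diol, via 2-lithio-4-methylfuran 8 (not isolated), via furyl ketone 9 (not isolated)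
Conditions: 7, t-BuLi, THF, −78 → −20 °C; then 6, −78 °C; then MeOH, NaBH4, −78 → 0 °C
Reagents that add atoms: none
Why: α-Lithiation of 3-methylfuran at the unhindered C5 (the minor 2,3-isomer is removed at the diol stage) and 1,2-addition to the dioxolanone carbonyl give, after collapse of the hemiketal with loss of pivalaldehyde, the α-hydroxy ketone, which NaBH4 reduces in the same pot; the new carbinol centre is irrelevant because it becomes sp2 later.

**Step 4**
Reactants: 10 (1RS,2R)-5-methyl-1-(4-methylfuran-2-yl)-2-(propan-2-yl)hex-5-ene-1,2-diol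
Product: 11 6-hydroxy-2-[(3R)-3-hydroxy-2,6-dimethylhept-6-en-3-yl]-5-methyl-2H-pyran-3(6H)-one
Conditions: NBS (1.0 equiv), NaHCO3, THF–H2O (4:1), 0 °C; used crude
Reagents that add atoms: water, O
Why: Achmatowicz rearrangement: bromonium-induced oxidative opening of the furfuryl alcohol and re-closure to the pyranone hemiacetal, the electron-rich furan reacting much faster with NBS than the isolated alkene.

**Step 5**
Reactants: 11 6-hydroxy-2-[(3R)-3-hydroxy-2,6-dimethylhept-6-en-3-yl]-5-methyl-2H-pyran-3(6H)-one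
Product: 14 (1S,2R,5R,7S)-2-hydroxy-5,8-dimethyl-2-(propan-2-yl)-11-oxatricyclo[5.3.1.0(1,5)]undec-8-en-10-one, via anomeric acetate 12 (not isolated), via oxidopyrylium ylide 13 (not isolated)
Conditions: Ac2O (1.1 equiv), i-Pr2NEt, DMAP (cat.), MeCN, 0 °C → rt; then DBU, 80 °C
Reagents that add atoms: none
Why: Anomeric acetylation, base-induced loss of acetic acid to the 3-oxidopyrylium ylide and intramolecular [5+2] cycloaddition close both carbocycles at once; the O–H···O⁻ hydrogen bond and A(1,3) strain hold the tertiary hydroxyl syn to the oxido oxygen (isopropyl towards the ring oxygen), so the alkene adds to the face that puts the quaternary methyl cis to the hydroxyl.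

**Step 6**
Reactants: 14 (1S,2R,5R,7S)-2-hydroxy-5,8-dimethyl-2-(propan-2-yl)-11-oxatricyclo[5.3.1.0(1,5)]undec-8-en-10-one
Product: 15 (3R,3aR,7S,8aR)-3,7-dihydroxy-6,8a-dimethyl-3-(propan-2-yl)-2,3,3a,7,8,8a-hexahydroazulen-4(1H)-one
Conditions: SmI2 (2.5 equiv), THF–MeOH, −78 °C; aq. NH4Cl
Reagents that add atoms: none
Why: SmI2 ketyl formation and cleavage of the α-alkoxy ketone C–O bond open the oxa-bridge to the γ-hydroxy enone; the samarium enolate is protonated where the oxygen left, which is also the thermodynamically preferred trans ring fusion of this epimerisable centre.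

**Step 7**
Reactants: 15 (3R,3aR,7S,8aR)-3,7-dihydroxy-6,8a-dimethyl-3-(propan-2-yl)-2,3,3a,7,8,8a-hexahydroazulen-4(1H)-one
Product: 16 (3R,3aR,8aR)-3-hydroxy-6,8a-dimethyl-3-(propan-2-yl)-1,2,3,3a,8,8a-hexahydroazulene-4,7-dione
Conditions: Dess–Martin periodinane, CH2Cl2, 0 °C → rt
Reagents that add atoms: none
Why: Dess–Martin oxidation of the secondary allylic alcohol gives the ene-dione, while the tertiary alcohol cannot be oxidised.

**Step 8**
Reactants: 16 (3R,3aR,8aR)-3-hydroxy-6,8a-dimethyl-3-(propan-2-yl)-1,2,3,3a,8,8a-hexahydroazulene-4,7-dione; 17 4-[(tert-butyldimethylsilyl)oxy]benzaldehyde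
Product: 18 (3R,3aS,4S,8aR)-4-hydroxy-6,8a-dimethyl-7-oxo-3-(propan-2-yl)-1,2,3,3a,4,7,8,8a-octahydroazulen-3-yl 4-[(tert-butyldimethylsilyl)oxy]benzoate
Conditions: 17 (5 equiv) premixed with SmI2 (0.3 equiv), THF, −10 °C; then 16, −10 °C
Reagents that add atoms: none
Why: Evans–Tishchenko reaction: the samarium hemiacetal formed on the tertiary oxygen transfers hydride intramolecularly to the β-hydroxy ketone carbonyl through a six-membered transition state, which acylates the tertiary oxygen, leaves the out-of-reach enone carbonyl untouched and, because the trans-fused ring holds that oxygen over one face of the ketone, sets the 4S carbinol.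

**Step 9**
Reactants: 18 (3R,3aS,4S,8aR)-4-hydroxy-6,8a-dimethyl-7-oxo-3-(propan-2-yl)-1,2,3,3a,4,7,8,8a-octahydroazulen-3-yl 4-[(tert-butyldimethylsilyl)oxy]benzoate
Product: 19 (3R,3aS,4S,8aR)-4-hydroxy-6,8a-dimethyl-7-oxo-3-(propan-2-yl)-1,2,3,3a,4,7,8,8a-octahydroazulen-3-yl 4-hydroxybenzoate (CNP0153637.1)
Conditions: HF·pyridine, THF–pyridine, 0 °C
Reagents that add atoms: none
Why: Fluoride cleavage of the aryl silyl ether under mildly acidic conditions avoids base-induced 1,3-acyl migration or ester cleavage.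

**Compound list**
1 | (R)-2-hydroxy-3-methylbutanoic acid | CC(C)[C@@H](O)C(=O)O | starting material
2 | pivalaldehyde (2,2-dimethylpropanal) | CC(C)(C)C=O | starting material
3 | (2R,5R)-2-tert-butyl-5-(propan-2-yl)-1,3-dioxolan-4-one | CC(C)[C@H]1O[C@@H](C(C)(C)C)OC1=O | intermediate
4 | 4-bromo-2-methylbut-1-ene | C=C(C)CCBr | starting material
5 | lithium (2R)-2-tert-butyl-5-(propan-2-yl)-1,3-dioxol-4-olate (lithium enolate of 3) | CC(C)C1=C(O[Li])O[C@H](C(C)(C)C)O1 | intermediate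
6 | (2R,5R)-2-tert-butyl-5-(3-methylbut-3-en-1-yl)-5-(propan-2-yl)-1,3-dioxolan-4-one | CC(C)[C@@]1(CCC(C)=C)O[C@@H](C(C)(C)C)OC1=O | intermediate
7 | 3-methylfuran | Cc1ccoc1 | starting material
8 | 2-lithio-4-methylfuran | [Li]c1cc(C)co1 | intermediate
9 | (2R)-2-hydroxy-5-methyl-1-(4-methylfuran-2-yl)-2-(propan-2-yl)hex-5-en-1-one (furyl ketone) | CC(C)[C@](O)(CCC(C)=C)C(=O)c1cc(C)co1 | intermediate
10 | (1RS,2R)-5-methyl-1-(4-methylfuran-2-yl)-2-(propan-2-yl)hex-5-ene-1,2-diol | CC(C)[C@](O)(CCC(C)=C)C(O)c1cc(C)co1 | intermediate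
11 | 6-hydroxy-2-[(3R)-3-hydroxy-2,6-dimethylhept-6-en-3-yl]-5-methyl-2H-pyran-3(6H)-one | CC(C)[C@](O)(CCC(C)=C)C1OC(O)C(C)=CC1=O | intermediate
12 | 6-[(3R)-3-hydroxy-2,6-dimethylhept-6-en-3-yl]-3-methyl-5-oxo-5,6-dihydro-2H-pyran-2-yl acetate (anomeric acetate) | CC(C)[C@](O)(CCC(C)=C)C1OC(OC(C)=O)C(C)=CC1=O | intermediate
13 | 2-[(3R)-3-hydroxy-2,6-dimethylhept-6-en-3-yl]-5-methylpyrylium-3-olate (oxidopyrylium ylide) | CC(C)[C@](O)(CCC(C)=C)c1[o+]cc(C)cc1[O-] | intermediate
14 | (1S,2R,5R,7S)-2-hydroxy-5,8-dimethyl-2-(propan-2-yl)-11-oxatricyclo[5.3.1.0(1,5)]undec-8-en-10-one | CC(C)[C@]1(O)CC[C@]2(C)C[C@@H]3O[C@]12C(=O)C=C3C | intermediate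
15 | (3R,3aR,7S,8aR)-3,7-dihydroxy-6,8a-dimethyl-3-(propan-2-yl)-2,3,3a,7,8,8a-hexahydroazulen-4(1H)-one | CC(C)[C@]1(O)CC[C@]2(C)C[C@H](O)C(C)=CC(=O)[C@@H]12 | intermediate
16 | (3R,3aR,8aR)-3-hydroxy-6,8a-dimethyl-3-(propan-2-yl)-1,2,3,3a,8,8a-hexahydroazulene-4,7-dione | CC(C)[C@]1(O)CC[C@]2(C)CC(=O)C(C)=CC(=O)[C@@H]12 | intermediate
17 | 4-[(tert-butyldimethylsilyl)oxy]benzaldehyde | CC(C)(C)[Si](C)(C)Oc1ccc(C=O)cc1 | starting material
18 | (3R,3aS,4S,8aR)-4-hydroxy-6,8a-dimethyl-7-oxo-3-(propan-2-yl)-1,2,3,3a,4,7,8,8a-octahydroazulen-3-yl 4-[(tert-butyldimethylsilyl)oxy]benzoate | CC(C)[C@]1(OC(=O)c3ccc(O[Si](C)(C)C(C)(C)C)cc3)CC[C@]2(C)CC(=O)C(C)=C[C@H](O)[C@@H]12 | intermediate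
19 | (3R,3aS,4S,8aR)-4-hydroxy-6,8a-dimethyl-7-oxo-3-(propan-2-yl)-1,2,3,3a,4,7,8,8a-octahydroazulen-3-yl 4-hydroxybenzoate | CC(C)[C@]1(OC(=O)c3ccc(O)cc3)CC[C@]2(C)CC(=O)C(C)=C[C@H](O)[C@@H]12 | target

**Totals**
Total step count: 9. Longest linear sequence: 9 (1 → 19).

**Three steps most likely to fail**

Step 5 (key cycloaddition). The new bond joins two fully substituted carbons, the free tertiary hydroxyl can be acetylated or trap the pyranone as a bridged ketal, and the facial selectivity rests on one hydrogen bond. Fallback, setting out from 11 and coming back at 14: acetylate and isolate 12 (Ac2O, pyridine, 0 °C), then cap the tertiary hydroxyl (TMSOTf, 2,6-lutidine, −78 °C) to give 6-[(3R)-2,6-dimethyl-3-(trimethylsilyloxy)hept-6-en-3-yl]-3-methyl-5-oxo-5,6-dihydro-2H-pyran-2-yl acetate F2. Run the cycloaddition on this protected substrate (DBU, MeCN, 80–120 °C, sealed tube) to give (1S,2R,5R,7S)-5,8-dimethyl-2-(propan-2-yl)-2-(trimethylsilyloxy)-11-oxatricyclo[5.3.1.0(1,5)]undec-8-en-10-one F3. Without the hydrogen bond the other diastereomer is expected in larger amount and is removed by chromatography. Cleaving the silyl ether (citric acid, MeOH) returns 14.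

Step 8 (Evans–Tishchenko on a tertiary carbinol). Hemiacetal formation may be too slow, the aroyl group may migrate to the new secondary hydroxyl, or Sm(III) may trigger retro-aldol opening. Fallback, setting out from 16 and coming back at 19: hydroxyl-directed reduction with Me4NBH(OAc)3 (MeCN–AcOH, −30 °C) gives (3R,3aS,4S,8aR)-3,4-dihydroxy-6,8a-dimethyl-3-(propan-2-yl)-2,3,3a,4,8,8a-hexahydroazulen-7(1H)-one F4. Selective silylation of the secondary alcohol (TESCl, imidazole, DMF, 0 °C) gives (3R,3aS,4S,8aR)-3-hydroxy-6,8a-dimethyl-3-(propan-2-yl)-4-(triethylsilyloxy)-2,3,3a,4,8,8a-hexahydroazulen-7(1H)-one F5. Yamaguchi acylation of the tertiary alcohol (4-[(tert-butyldimethylsilyl)oxy]benzoic acid, 2,4,6-trichlorobenzoyl chloride, Et3N, DMAP, toluene, 80 °C) gives (3R,3aS,4S,8aR)-6,8a-dimethyl-7-oxo-3-(propan-2-yl)-4-(triethylsilyloxy)-1,2,3,3a,4,7,8,8a-octahydroazulen-3-yl 4-[(tert-butyldimethylsilyl)oxy]benzoate F6. Global desilylation (HF·pyridine, THF, 0 °C) gives 19 directly.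

Step 2 (alkylation of a hindered enolate with an unactivated homoallylic bromide). E2 elimination to isoprene or enolate decomposition may win. Fallback, setting out from 3 and coming back at 6: add the lithium enolate 5 in a conjugate (Michael) addition to but-3-en-2-one (THF, −78 °C, same approach anti to tert-butyl) to give (2R,5R)-2-tert-butyl-5-(3-oxobutyl)-5-(propan-2-yl)-1,3-dioxolan-4-one F1. Wittig methylenation of the ketone (Ph3P=CH2, THF, 0 °C) returns 6.

**Further compounds**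
F1 | step 2 | (2R,5R)-2-tert-butyl-5-(3-oxobutyl)-5-(propan-2-yl)-1,3-dioxolan-4-one | CC(C)[C@@]1(CCC(C)=O)O[C@@H](C(C)(C)C)OC1=O
F2 | step 5 | 6-[(3R)-2,6-dimethyl-3-(trimethylsilyloxy)hept-6-en-3-yl]-3-methyl-5-oxo-5,6-dihydro-2H-pyran-2-yl acetate | CC(C)[C@](O[Si](C)(C)C)(CCC(C)=C)C1OC(OC(C)=O)C(C)=CC1=O
F3 | step 5 | (1S,2R,5R,7S)-5,8-dimethyl-2-(propan-2-yl)-2-(trimethylsilyloxy)-11-oxatricyclo[5.3.1.0(1,5)]undec-8-en-10-one | CC(C)[C@]1(O[Si](C)(C)C)CC[C@]2(C)C[C@@H]3O[C@]12C(=O)C=C3C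
F4 | step 8 | (3R,3aS,4S,8aR)-3,4-dihydroxy-6,8a-dimethyl-3-(propan-2-yl)-2,3,3a,4,8,8a-hexahydroazulen-7(1H)-one | CC(C)[C@]1(O)CC[C@]2(C)CC(=O)C(C)=C[C@H](O)[C@@H]12
F5 | step 8 | (3R,3aS,4S,8aR)-3-hydroxy-6,8a-dimethyl-3-(propan-2-yl)-4-(triethylsilyloxy)-2,3,3a,4,8,8a-hexahydroazulen-7(1H)-one | CC(C)[C@]1(O)CC[C@]2(C)CC(=O)C(C)=C[C@H](O[Si](CC)(CC)CC)[C@@H]12
F6 | step 8 | (3R,3aS,4S,8aR)-6,8a-dimethyl-7-oxo-3-(propan-2-yl)-4-(triethylsilyloxy)-1,2,3,3a,4,7,8,8a-octahydroazulen-3-yl 4-[(tert-butyldimethylsilyl)oxy]benzoate | CC(C)[C@]1(OC(=O)c3ccc(O[Si](C)(C)C(C)(C)C)cc3)CC[C@]2(C)CC(=O)C(C)=C[C@H](O[Si](CC)(CC)CC)[C@@H]12
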